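The data come from a simulation from invented constants, noise included.

What I wanted to know of this flask was how many links stand at the asked time, and what, if anything, has stopped it by then.

| flask | solid first end groups | second end groups | protic impurity | remark | time |
|---|---|---|---|---|---|
| zeta | 0.12 M | 0.90 equiv | 0.025 M | run made earlier |  |
| eta | 0.50 M | 0.90 equiv | 0.025 M | run made earlier |  |
| alpha | 0.25 M | 1.8 equiv | 0.025 M | run made earlier |  |
| flask | 0.25 M | 0.900 equiv | 0.0250 M |  | 12 d |

| run | time / d | links / % | solid first end groups / % |
|---|---|---|---|
| zeta | 1.67 | 69 | 0 |
| zeta | 3.00 | 71 | 2 |
| zeta | 5.00 | 69 | 2 |
| zeta | 6.00 | 71 | 0 |
| zeta | 8.00 | 67 | 2 |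
| zeta | 10.0 | 68 | 2 |
| eta | 1.67 | 86 | 0 |
| eta | 3.00 | 85 | 3 |
| eta | 5.00 | 85 | 0 |
| eta | 6.00 | 81 | 0 |
| eta | 8.00 | 89 | 0 |
| eta | 10.0 | 84 | 0 |
| alpha | 0.833 | 101 | 1 |
| alpha | 1.67 | 99 | 2 |
| alpha | 2.50 | 101 | 0 |
| alpha | 5.00 | 102 | 0 |
| alpha | 10.0 | 101 | 0 |

(readings scatter by 2 percentage points)

- as a solid, counted per litre of solution: solid first end groups
- on the list of suspects stand: solid first end groups <-> first end groups; first end groups + second end groups -> links; second end groups + protic impurity -> quenched reagent
- at the start none of the solid first end groups is in solution
- what has only dissolved of solid first end groups counts as not reacted
- the reaction counts as stopped when no species that holds the solid first end groups changes by six tenths of a point or more over the second half of the time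

- at 12 d, what has stopped the reaction, if anything has (for what has run out or reacted, a solid counts together with what of it has only dissolved) (it is still moving / the second end groups has run out first / all of the solid first end groups has reacted)
- links at 12 d, in percent of the solid first end groups charged

At the bench I would say that each protic impurity costs one second end group and each second end group left makes one link, which treats second end groups as the limiting reagent. So I took second end groups charged less protic impurity, per solid first end groups charged, which for this flask is 80.0%, and called it the net reagent share. In the zeta run the share is 69.2% and in the eta run 85.0%, and links there read near 69% and 85%, with a scatter of 2 percentage points.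

The border shows in the alpha run, where the same ratio is 170%, yet links read 101%. In the alpha run links read about the whole charge of solid first end groups, so I trusted the rule only for a share below that reading, and this flask stands under it. The earlier runs read flat within their scatter from 1.67 d, which is earlier than the 12 d asked.

The forecast gave 80% links and said that the second end groups has run out first, on the ground that “the impurity takes its full share of reagent”.

These steps stood behind the flask:

    solid first end groups ⇌ first end groups, rate k1*(cs1 - [first end groups]) while solid is left; crystals form when [first end groups] > cs1 (solubility = 0.230 M, k = 0.343 h⁻¹)
    first end groups + second end groups → links (k = 2.36 M⁻¹ h⁻¹)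
    second end groups + protic impurity → quenched reagent (k = 5.87 M⁻¹ h⁻¹)

At 12 d the flask gave 80.0% links, and the outcome was that the second end groups has run out first, with 0% of the second end groups left. The share counts the protic impurity as wholly spent, whereas this flask kept 0.14% of it unbound. The neighbouring flask with 0.540 equiv of second end groups, its other charges and the time held, kept a larger part of its protic impurity. Its net reagent share is 44.0%, and it ended at 44.5% links, with 5.4% of its protic impurity still unbound.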